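**Retrosynthetic overview**

- The strategy rests on the two identical N1–C(CH3)2–CH=CH2 units of polonidine A. Each indole nitrogen (in the pyrrole ring of each indole) bears a fully substituted carbon with two methyl groups and a vinyl group. This carbon is traced back to an N–CH2–CO2Et carbon: the methyl groups come from enolate C-methylation and the vinyl group from the ester carbon.
- No ring is formed in the route. Both indole ring systems and the C3–CH2–C3′ bridge are bought as 3,3′-diindolylmethane (1).
- Disconnections, read forward: two N–CH2 bonds (1 + ethyl bromoacetate 2 → diester 3); four C–CH3 bonds in one flask (3 + iodomethane 4 → 5 → 6); two ester-to-aldehyde reductions (6 → 7); two C=CH2 bonds by Wittig methylenation (7 + phosphonium salt 8 → ylide 9 → target 10).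

Key step: step 2

Remark on the chemistry: bis(indol-3-yl)methanes are cleaved at the bridge by acid and lose hydride from the bridge to oxidants, so the main route is run under argon and uses only basic or reducing reagents.

**Route**

Step 1
Reactants: 1 3,3′-diindolylmethane; 2 ethyl bromoacetate
Product: 3 diethyl 2,2′-[methylenebis(indole-3,1-diyl)]diacetate
Conditions: NaH (2.4 equiv), DMF, 0 °C, 30 min; then 2 (2.6 equiv), 0 °C → rt
Reagents that add atoms: ethyl bromoacetate, CCOC(=O)CBr
Why: NaH removes both indole N–H protons and the bis(indolide), with C3 blocked and the sodium ion pair loosened by DMF, should undergo SN2 N-alkylation on the activated primary bromide (standard indole N-alkylation).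

Step 2
Reactants: 3 diethyl 2,2′-[methylenebis(indole-3,1-diyl)]diacetate; 4 iodomethane
Product: 6 diethyl 2,2′-[methylenebis(indole-3,1-diyl)]bis(2-methylpropanoate), via bis(α-methyl) diester 5 (not isolated)
Conditions: 3 added to LiN(i-Pr)2 (2.3 equiv), THF, −78 °C, then MeI (2.4 equiv), −78 → −20 °C; recool to −78 °C, LiN(i-Pr)2 (2.6 equiv), DMPU, then MeI (4 equiv), −78 °C → rt
Reagents that add atoms: iodomethane, CI
Why: LiN(i-Pr)2 removes one α-hydrogen from each N–CH2–CO2Et group and the resulting ester enolates are C-methylated by SN2 attack on iodomethane to give 5; the second charge of base and iodomethane repeats the cycle on the remaining α-hydrogen of each arm, so that four C–CH3 bonds and both N–C(CH3)2–CO2Et carbons of 6 are formed in one flask. The closest known reaction type is the exhaustive α-methylation of N-azolyl- and N-indolylacetate ester enolates to α,α-dimethyl esters. No ring is closed. No stereocentre remains in 6, because each new fully substituted carbon carries two identical methyl groups, and the two stereocentres of 5 (meso and racemic forms) are erased in the second cycle. The step needs site selectivity for the ester α-carbons over the C3–CH2–C3′ bridge and the indole C2–H, and C- over O-methylation: the ester α-hydrogens are more acidic than the bridge or C2 hydrogens by several pK units, so the amide base at −78 °C should touch only them, and the soft electrophile iodomethane alkylates lithium enolates at carbon. Claisen self-condensation is held back by adding the ester to excess base at −78 °C, and DMPU in the second cycle should speed methylation of the more hindered α-branched enolate.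

Step 3
Reactants: 6 diethyl 2,2′-[methylenebis(indole-3,1-diyl)]bis(2-methylpropanoate)
Product: 7 2,2′-[methylenebis(indole-3,1-diyl)]bis(2-methylpropanal)
Conditions: i-Bu2AlH (2.3 equiv, 1 M in toluene), CH2Cl2, −78 °C; MeOH, −78 °C; aq. KNaC4H4O6, rt
Reagents that add atoms: none
Why: Partial ester reduction with i-Bu2AlH, in which hydride delivery gives a tetrahedral aluminium hemiacetal that is held at −78 °C by the adjacent fully substituted carbon and should release the aldehyde only on the cold methanol and tartrate quench, while the reducing medium leaves the oxidation-prone bis(indol-3-yl)methane untouched.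

Step 4
Reactants: 7 2,2′-[methylenebis(indole-3,1-diyl)]bis(2-methylpropanal); 8 methyltriphenylphosphonium bromide
Product: 10 polonidine A, via methylenetriphenylphosphorane 9 (not isolated)
Conditions: 8 (3.0 equiv), KOt-Bu (2.8 equiv), THF, 0 °C → rt, 30 min; then 7, 0 °C → rt
Reagents that add atoms: methyltriphenylphosphonium bromide, C[P+](c1ccccc1)(c1ccccc1)c1ccccc1.[Br-]
Why: Wittig methylenation, in which the small unstabilised ylide 9 adds to both aldehydes, which have no α-hydrogen and so cannot enolise under the basic conditions, and the oxaphosphetanes should collapse to the two terminal vinyl groups and Ph3P=O.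

**Compound list**

1 | 3,3′-diindolylmethane [bis(1H-indol-3-yl)methane] | c1ccc2c(c1)c(Cc1c[nH]c3ccccc13)c[nH]2 | starting material
2 | ethyl bromoacetate | CCOC(=O)CBr | starting material
3 | diethyl 2,2′-[methylenebis(indole-3,1-diyl)]diacetate (each indole N1 carries CH2CO2Et) | CCOC(=O)Cn1cc(Cc2cn(CC(=O)OCC)c3ccccc23)c2ccccc21 | intermediate
4 | iodomethane | CI | starting material
5 | diethyl 2,2′-[methylenebis(indole-3,1-diyl)]dipropanoate (each N1 carries CH(CH3)CO2Et; mixture of meso and racemic diastereomers; formed in the flask, not isolated) | CCOC(=O)C(C)n1cc(Cc2cn(C(C)C(=O)OCC)c3ccccc23)c2ccccc21 | intermediate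
6 | diethyl 2,2′-[methylenebis(indole-3,1-diyl)]bis(2-methylpropanoate) (each N1 carries C(CH3)2CO2Et; achiral) | CCOC(=O)C(C)(C)n1cc(Cc2cn(C(C)(C)C(=O)OCC)c3ccccc23)c2ccccc21 | intermediate
7 | 2,2′-[methylenebis(indole-3,1-diyl)]bis(2-methylpropanal) (each N1 carries C(CH3)2CHO; achiral) | O=CC(C)(C)n1cc(Cc2cn(C(C)(C)C=O)c3ccccc23)c2ccccc21 | intermediate
8 | methyltriphenylphosphonium bromide | C[P+](c1ccccc1)(c1ccccc1)c1ccccc1.[Br-] | starting material
9 | methylenetriphenylphosphorane (ylide; formed in the flask, not isolated) | C=P(c1ccccc1)(c1ccccc1)c1ccccc1 | intermediate
10 | polonidine A, bis[1-(2-methylbut-3-en-2-yl)-1H-indol-3-yl]methane (achiral) | C=CC(C)(C)n1cc(Cc2cn(C(C)(C)C=C)c3ccccc23)c2ccccc21 | target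

**Step count**

Total steps: 4. Longest linear sequence: 4 steps (1 → 3 → 6 → 7 → 10).

**Steps most likely to fail, with fallbacks**

Step 2. The second methylation may stall at the hindered α-branched enolate on one arm, or an enolate may attack an ester group in a Claisen-type self-condensation. Either would leave partly methylated or condensed material that is hard to separate. The fallback forms the C–N bond to a ready-made quaternary carbon instead of building that carbon by C–C bond formation. It sets out from 1, which is N-alkylated at both nitrogens with ethyl 2-bromo-2-methylpropanoate (CCOC(=O)C(C)(C)Br; Cs2CO3, DMF, 60 °C). This is a known but less efficient hindered N-alkylation, in which E2 loss of HBr from the bromoester competes. It comes back to the route at 6 (new compounds on this path: none F0).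

Step 3. Reduction may run past the aldehyde stage on one or both arms, or the two arms may be reduced unevenly, so that ester, aldehyde and alcohol termini form side by side. The fallback separates reduction from adjustment of the oxidation level. It sets out from 6, which is fully reduced with LiAlH4 (THF, 0 °C) to the diol 2,2′-[methylenebis(indole-3,1-diyl)]bis(2-methylpropan-1-ol) F1. Both neopentyl-type alcohols are then oxidised under Parikh–Doering conditions (SO3·pyridine, DMSO, i-Pr2NEt, CH2Cl2, 0 °C), chosen because they are mild toward the electron-rich indoles and the bridge. The fallback comes back to the route at 7.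

Step 4. Addition of the ylide to the second neopentyl-type aldehyde may be sluggish, so that olefination stops half-way. The fallback is a Peterson olefination, which splits the olefination into addition and elimination. It sets out from 7, to which Me3SiCH2MgCl (C[Si](C)(C)C[Mg]Cl; THF, 0 °C) is added at both aldehydes to give the bis(β-hydroxysilane) 3,3′-[methylenebis(indole-3,1-diyl)]bis[3-methyl-1-(trimethylsilyl)butan-2-ol] F2, a mixture of diastereomers of no consequence. Base-mediated syn-elimination (KH, THF, rt) then forms both vinyl groups without acid. The fallback comes back to the route at 10.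

**Further compounds**

F0 | step 2 | none | none
F1 | step 3 | 2,2′-[methylenebis(indole-3,1-diyl)]bis(2-methylpropan-1-ol) | OCC(C)(C)n1cc(Cc2cn(C(C)(C)CO)c3ccccc23)c2ccccc21
F2 | step 4 | 3,3′-[methylenebis(indole-3,1-diyl)]bis[3-methyl-1-(trimethylsilyl)butan-2-ol] (mixture of diastereomers) | C[Si](C)(C)CC(O)C(C)(C)n1cc(Cc2cn(C(C)(C)C(O)C[Si](C)(C)C)c3ccccc23)c2ccccc21
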